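The six-membered carbocycle is numbered as follows: C1 is the quaternary carbinol that carries C7H2OBz, C2 and C3 hold the acetates, C4=C5 is the alkene, and C6 is the free carbinol. Once C4 is written as a carbonyl, a mirror plane through C1, C4 and C7 emerges. The ring is then a latent achiral para-quinol ether with prochiral C1 and enantiotopic enone arms C2=C3 and C5=C6. A chiral primary-amine salt and H2O2 epoxidise C5=C6 only. This single operation forms C5–O and C6–O, closes the oxirane and fixes C1, C5 and C6. The precursor is 4-(benzoyloxymethyl)-4-(tert-butyldimethylsilyloxy)cyclohexa-2,5-dienone. Afterwards the untouched arm gives the cis-diacetate, and a Wharton transposition turns the epoxy ketone into C4=C5/C6–OH.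

Key step: step 4

Conventions: the numbering above is used for every compound and every CIP descriptor. "Lower face" is the ring face that carries C7 and "upper face" is the one that carries the C1 oxygen. TBS = tert-butyldimethylsilyl, Bz = benzoyl. Descriptor changes at C1 and C3 along the route reflect CIP priorities only, not inversions.

Assumption: the quinidine-derived amine salt is taken to give the (5R,6S)-oxirane. If its sense of induction proves opposite, the quinine-derived pseudoenantiomer is used and nothing else changes.

Design notes: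
- **Benzoate installation.** The benzoate is introduced under neutral Mitsunobu conditions. An acyl chloride with base would acylate the phenol first, and the phenoxide of a 4-hydroxybenzyl ester expels carboxylate.
- **Choice of TBS on O1.** TBS is the largest silyl group that a tertiary quinol hydroxyl accepts reliably and that HF still removes beside three esters. It is the shield of the upper face in steps 4 and 5.

Step 1
Reactants: 1 4-hydroxybenzyl alcohol; 2 benzoic acid
Product: 3 4-hydroxybenzyl benzoate
Conditions: PPh3, DIAD, THF, 0 °C to rt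
Reagents that add atoms: benzoic acid (2), O=C(O)c1ccccc1
Why: Mitsunobu esterification: PPh3/DIAD activates only the alcoholic hydroxyl and the far more acidic benzoic acid, not the phenol, acts as pronucleophile, so the benzylic ester forms under neutral conditions that neither acylate the phenol nor expel benzoate through a quinone methide; no stereocentre is created.

Step 2
Reactants: 3 4-hydroxybenzyl benzoate
Product: 4 (1-hydroxy-4-oxocyclohexa-2,5-dien-1-yl)methyl benzoate (achiral para-quinol)
Conditions: PhI(OAc)2, MeCN/H2O (3:1), 0 °C
Reagents that add atoms: water, O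
Why: Hydroxylative oxidative dearomatisation of a para-substituted phenol by a hypervalent iodine reagent: two-electron oxidation makes the substituted para carbon electrophilic and water is captured there, the weakly acidic medium spares the base-labile para-hydroxybenzyl ester, and the product is achiral because C1 lies on the mirror plane.

Step 3
Reactants: 4 para-quinol; 5 tert-butyldimethylsilyl trifluoromethanesulfonate
Product: 6 4-(benzoyloxymethyl)-4-(tert-butyldimethylsilyloxy)cyclohexa-2,5-dienone (achiral)
Conditions: 2,6-lutidine, CH2Cl2, 0 °C to rt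
Reagents that add atoms: tert-butyldimethylsilyl trifluoromethanesulfonate (5), CC(C)(C)[Si](C)(C)OS(=O)(=O)C(F)(F)F
Why: Silyl triflate silylation of a tertiary alcohol with a hindered pyridine base; the quinol hydroxyl is flanked by two flat sp2 carbons and should accept TBS, benzoate and dienone are inert, and the mirror plane is kept.

Step 4
Reactants: 6 silylated para-quinol dienone
Product: 10 (1R,5R,6S)-monoepoxy enone [(1R,5R,6S)-5-(tert-butyldimethylsilyloxy)-2-oxo-7-oxabicyclo[4.1.0]hept-3-en-5-yl]methyl benzoate (oxirane on the lower face; C2=C3–C4=O intact), via iminium ion 7 (not isolated), via hydroperoxy dienamine 8 (not isolated), via epoxy iminium ion 9 (not isolated)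
Conditions: 9-amino-9-deoxy-epi-quinidine (10 mol %), CF3CO2H (20 mol %), 30% aq H2O2 (1.2 equiv), 1,4-dioxane, 30 °C
Reagents that add atoms: hydrogen peroxide, OO; 9-amino-9-deoxy-epi-quinidine, COc1ccc2nccc([C@@H](N)[C@H]3C[C@@H]4CCN3C[C@@H]4C=C)c2c1 (bound only in 7, 8 and 9; released again on hydrolysis)
Why: Proposed new method: the primary amine condenses with the C4 ketone to give iminium ion 7, H2O2 held by the quinuclidine site adds to C6 to give hydroperoxy dienamine 8, the enamine carbon C5 then attacks the proximal peroxide oxygen and expels water to give epoxy iminium ion 9, and hydrolysis releases 10 and the catalyst. The closest known reaction type is the amine-salt-catalysed asymmetric Weitz–Scheffer epoxidation of simple cyclic enones with aqueous H2O2, while catalytic desymmetrisation of 4,4-disubstituted cyclohexadienones is established only for conjugate additions, so epoxidative desymmetrisation of a para-quinol ether is the untested element. The oxirane closes in a 3-exo-tet mode on the face where the peroxide entered, which makes C5–O and C6–O cis by necessity. The chiral ion pair dictates the absolute sense of attack on a β-carbon and so sets C6 and C5, whereas C1 becomes stereogenic through the arm that reacts: one and the same sense of attack corresponds to the lower face of C5=C6 or to the upper face of C2=C3, so the facial bias of the substrate translates catalyst control into the configuration at C1. The step therefore needs lower-face selectivity, which is entrusted to the TBS group that should prefer to sit over the ring anti to C7 and is supported by the electron-poor C1–C7 bond and the weakly basic silyl ether oxygen, both of which should damp the oxygen-side preference known for small quinol derivatives; any leakage would appear as a separable C1 epimer and not as loss of enantiopurity. Mono-epoxidation is secured by limiting H2O2, because in 10 the surviving enone offers the catalyst its matched sense only on the shielded upper face, while the minor enantiomer still has a matched open face and should be consumed preferentially.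

Step 5
Reactants: 10 monoepoxy enone
Product: 11 (1S,2R,3S,5R,6S)-2,3-dihydroxy-5,6-epoxy ketone (C2–OH and C3–OH cis and on the lower face; C1–OTBS on the upper face)
Conditions: OsO4 (5 mol %), NMO, citric acid, t-BuOH/acetone/H2O, rt
Reagents that add atoms: osmium tetroxide, O=[Os](=O)(=O)=O; N-methylmorpholine N-oxide, C[N+]1([O-])CCOCC1; water, O
Why: Catalytic OsO4/NMO syn-dihydroxylation of the only remaining alkene: the suprafacial [3+2] addition makes C2–O and C3–O cis, and it should occur on the lower face, anti to the allylic C1–O bond as is normal for osmylation of allylic ethers and away from the silyl group, while citric acid keeps the medium slightly acidic to protect the β-hydroxy ketone and to speed turnover with the electron-poor enone.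

Step 6
Reactants: 11 diol
Product: 12 (1R,2R,3S,5R,6S)-2,3-O-isopropylidene-5,6-epoxy ketone (cis-fused dioxolane on the lower face)
Conditions: Me2C(OMe)2, PPTS (cat.), CH2Cl2, rt
Reagents that add atoms: 2,2-dimethoxypropane, COC(C)(C)OC
Why: Acid-catalysed transketalisation of the cis-1,2-diol to a cis-fused dioxolane, which blocks epimerisation at C3, makes the C3 oxygen a poor leaving group for the hydrazone chemistry that follows and marks C2/C3 as distinct from the later C6 hydroxyl; no stereocentre changes.

Step 7
Reactants: 12 acetonide epoxy ketone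
Product: 15 (1R,2R,3R,6S)-allylic alcohol (C4=C5; free C6–OH on the lower face; acetonide and C1–OTBS and C7–OBz retained), via epoxy hydrazone 13 (not isolated), via alkenyl diazene 14 (not isolated)
Conditions: N2H4·H2O (2.5 equiv), AcOH (0.5 equiv), MeOH, 0 °C to rt
Reagents that add atoms: hydrazine, NN (its nitrogen atoms are present only in 13 and 14 and leave as N2; 15 keeps only hydrogen from it)
Why: Wharton transposition: hydrazone 13 opens the strained oxirane at C5–O to give alkenyl diazene 14, which loses N2 and takes up hydrogen at C4, so C4=C5 appears and the C6–O bond, never broken, keeps its configuration; the unstrained C3 ketal oxygen should not compete as leaving group, and the neopentyl-type benzoate should outlast a short exposure to buffered hydrazine.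

Step 8
Reactants: 15 allylic alcohol; 5 tert-butyldimethylsilyl trifluoromethanesulfonate
Product: 16 (1S,2R,3R,6S)-1,6-bis-TBS ether acetonide
Conditions: 2,6-lutidine, CH2Cl2, −40 to 0 °C
Reagents that add atoms: tert-butyldimethylsilyl trifluoromethanesulfonate (5), CC(C)(C)[Si](C)(C)OS(=O)(=O)C(F)(F)F
Why: Silyl triflate silylation of the hindered secondary allylic alcohol masks C6–OH with the same group as C1–OH so that both fall in one final operation, and any TBS that had wandered from O1 to O6 in step 7 would converge on the same bis-silyl ether.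

Step 9
Reactants: 16 bis-TBS ether acetonide
Product: 17 (1S,2R,3R,6S)-2,3-diol 1,6-bis-TBS ether
Conditions: CF3CO2H/H2O (9:1), CH2Cl2, 0 °C
Reagents that add atoms: none
Why: Acid hydrolysis of the ketal: the dioxolane should hydrolyse through its stabilised oxocarbenium ion much faster than the two congested TBS ethers are cleaved, esters are inert, and no C–O bond to a stereocentre is broken.

Step 10
Reactants: 17 diol
Product: 18 (1S,2R,3R,6S)-2,3-diacetate 1,6-bis-TBS ether
Conditions: Ac2O, pyridine, DMAP (cat.), CH2Cl2, rt
Reagents that add atoms: acetic anhydride, CC(=O)OC(C)=O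
Why: DMAP-catalysed acetylation (nucleophilic acyl-transfer catalysis) of the two free secondary hydroxyls with retention, all other oxygens being blocked.

Step 11
Reactants: 18 diacetate bis-TBS ether
Product: 19 target, (1R,2R,3R,6S)-2,3-diacetoxy-1-(benzoyloxymethyl)cyclohex-4-ene-1,6-diol = [(1R,2S,5R,6R)-5,6-diacetoxy-1,2-dihydroxycyclohex-3-en-1-yl]methyl benzoate
Conditions: 48% aq HF, MeCN, 0 °C to rt (polypropylene vessel)
Reagents that add atoms: none
Why: Fluoride-driven desilylation under acidic conditions removes both TBS groups, while the acidic medium avoids the acyl migration and ester loss that a basic fluoride source could cause among O1, O2, O6 and O7; no stereocentre is touched.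

Compound list
1 | 4-hydroxybenzyl alcohol | OCc1ccc(O)cc1 | starting material
2 | benzoic acid | O=C(O)c1ccccc1 | starting material
3 | 4-hydroxybenzyl benzoate | O=C(OCc1ccc(O)cc1)c1ccccc1 | intermediate
4 | (1-hydroxy-4-oxocyclohexa-2,5-dien-1-yl)methyl benzoate | O=C1C=CC(O)(COC(=O)c2ccccc2)C=C1 | intermediate
5 | tert-butyldimethylsilyl trifluoromethanesulfonate | CC(C)(C)[Si](C)(C)OS(=O)(=O)C(F)(F)F | starting material
6 | 4-(benzoyloxymethyl)-4-(tert-butyldimethylsilyloxy)cyclohexa-2,5-dienone | O=C1C=CC(O[Si](C)(C)C(C)(C)C)(COC(=O)c2ccccc2)C=C1 | intermediate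
7 | iminium ion of 6 with the catalyst amine (C4=N+H; trifluoroacetate counter-ion; C=N geometry not fixed) | COc1ccc2nccc([C@@H]([NH+]=C3C=CC(O[Si](C)(C)C(C)(C)C)(COC(=O)c4ccccc4)C=C3)[C@H]3C[C@@H]4CCN3C[C@@H]4C=C)c2c1 | intermediate
8 | hydroperoxy dienamine (C6–OOH on the lower face; C4(NHR)=C5; C2=C3) | COc1ccc2nccc([C@@H](NC3=C[C@H](OO)[C@](O[Si](C)(C)C(C)(C)C)(COC(=O)c4ccccc4)C=C3)[C@H]3C[C@@H]4CCN3C[C@@H]4C=C)c2c1 | intermediate
9 | epoxy iminium ion (iminium form of 10) | COc1ccc2nccc([C@@H]([NH+]=C3C=C[C@@](O[Si](C)(C)C(C)(C)C)(COC(=O)c4ccccc4)[C@H]4O[C@@H]34)[C@H]3C[C@@H]4CCN3C[C@@H]4C=C)c2c1 | intermediate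
10 | (1R,5R,6S)-monoepoxy enone | O=C1C=C[C@@](O[Si](C)(C)C(C)(C)C)(COC(=O)c2ccccc2)[C@H]2O[C@@H]12 | intermediate
11 | (1S,2R,3S,5R,6S)-2,3-dihydroxy-5,6-epoxy ketone | O[C@@H]1[C@H](O)C(=O)[C@@H]2O[C@@H]2[C@]1(O[Si](C)(C)C(C)(C)C)COC(=O)c1ccccc1 | intermediate
12 | (1R,2R,3S,5R,6S)-2,3-O-isopropylidene-5,6-epoxy ketone | CC1(C)O[C@@H]2[C@H](O1)C(=O)[C@@H]3O[C@@H]3[C@]2(O[Si](C)(C)C(C)(C)C)COC(=O)c1ccccc1 | intermediate
13 | C4 hydrazone of 12 | CC1(C)O[C@@H]2[C@H](O1)C(=NN)[C@@H]3O[C@@H]3[C@]2(O[Si](C)(C)C(C)(C)C)COC(=O)c1ccccc1 | intermediate
14 | alkenyl diazene (C4(N=NH)=C5; C6–OH) | CC1(C)O[C@@H]2[C@H](O1)C(N=N)=C[C@H](O)[C@]2(O[Si](C)(C)C(C)(C)C)COC(=O)c1ccccc1 | intermediate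
15 | (1R,2R,3R,6S)-allylic alcohol acetonide | CC1(C)O[C@@H]2[C@H](O1)C=C[C@H](O)[C@]2(O[Si](C)(C)C(C)(C)C)COC(=O)c1ccccc1 | intermediate
16 | (1S,2R,3R,6S)-1,6-bis-TBS ether acetonide | CC1(C)O[C@@H]2[C@H](O1)C=C[C@H](O[Si](C)(C)C(C)(C)C)[C@]2(O[Si](C)(C)C(C)(C)C)COC(=O)c1ccccc1 | intermediate
17 | (1S,2R,3R,6S)-2,3-diol 1,6-bis-TBS ether | O[C@@H]1[C@H](O)C=C[C@H](O[Si](C)(C)C(C)(C)C)[C@]1(O[Si](C)(C)C(C)(C)C)COC(=O)c1ccccc1 | intermediate
18 | (1S,2R,3R,6S)-2,3-diacetate 1,6-bis-TBS ether | CC(=O)O[C@@H]1[C@H](OC(C)=O)C=C[C@H](O[Si](C)(C)C(C)(C)C)[C@]1(O[Si](C)(C)C(C)(C)C)COC(=O)c1ccccc1 | intermediate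
19 | [(1R,2S,5R,6R)-5,6-diacetoxy-1,2-dihydroxycyclohex-3-en-1-yl]methyl benzoate | CC(=O)O[C@@H]1[C@H](OC(C)=O)C=C[C@H](O)[C@]1(O)COC(=O)c1ccccc1 | target

Total step count: 11. Longest linear sequence: 11 steps (1 to 19).

Steps most likely to fail

**Step 4.** Several processes could defeat it:
- slow or reversible iminium formation on the hindered cross-conjugated dienone;
- entry of the peroxide on the upper face;
- weak discrimination between the two arms;
- a second epoxidation.

The fallback uses known chemistry. It takes the relative configuration from hydroxyl direction and the absolute configuration from resolution. It sets out from 6 and comes back at 10. Luche reduction (NaBH4, CeCl3·7H2O, MeOH, −78 °C) gives two achiral C4 epimers. The one with C4–OH on the lower face, cis-dienol F1, is separated, and the other is returned to 6 with MnO2. VO(acac)2/t-BuOOH (1 equiv, CH2Cl2, 0 °C) transfers oxygen from the hydroxyl-bearing lower face to either of the two equivalent alkenes and gives racemic syn-epoxy alcohol F2. Dess–Martin periodinane then gives racemic epoxy enone F3. Preparative chromatography on a chiral stationary phase delivers 10.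

**Step 5.** The processes at risk are:
- slow osmylation of the hindered, electron-poor alkene;
- erosion of facial selectivity, because the oxirane and C7 sit on the face to be attacked;
- β-elimination or silyl and benzoyl migration in the free diol.

The fallback replaces steric control by hydrogen-bond delivery. It sets out from 10 and comes back at 11. Luche reduction, with hydride arriving anti to the oxirane, gives epoxy allylic alcohol F4 with C4–OH on the lower face. Stoichiometric OsO4·TMEDA (CH2Cl2, −78 °C) is drawn to that face by a hydrogen bond from C4–OH, and the now electron-richer alkene gives the stable chelated osmate ester F5. With the diol masked in this form, Dess–Martin periodinane restores the C4 carbonyl to give keto osmate ester F6. Aqueous Na2SO3 in THF then frees 11.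

**Step 7.** The processes at risk are:
- hydrazinolysis of the benzoate;
- expulsion of the C3 oxygen instead of oxirane opening;
- unproductive decay of the diazene.

The fallback is free of hydrazine. It sets out from 12 and comes back at 15. NaBH4/CeCl3·7H2O (MeOH, −40 °C) reduces C4 from the open upper face to epoxy alcohol F7, with C4–OH on the lower face. MsCl/Et3N gives epoxy mesylate F8. NaI in hot butanone displaces the mesylate with inversion (Finkelstein reaction) to give epoxy iodide F9, which is not isolated. Zinc dust then triggers reductive β-elimination of the C4–I and C5–O bonds, which lie anti to each other. This opens the oxirane to C4=C5 with the C6–O bond untouched.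

Further compounds
F1 | step 4 | cis-dienol: 4-(benzoyloxymethyl)-4-(TBSO)cyclohexa-2,5-dien-1-ol with C4–OH and C7 on the same face (achiral) | O[C@H]1C=C[C@@](O[Si](C)(C)C(C)(C)C)(COC(=O)c2ccccc2)C=C1
F2 | step 4 | racemic syn-epoxy alcohol (C4–OH, oxirane and C7 all on the lower face) | O[C@H]1C=C[C@@](O[Si](C)(C)C(C)(C)C)(COC(=O)c2ccccc2)[C@H]2O[C@@H]12.O[C@@H]1C=C[C@](O[Si](C)(C)C(C)(C)C)(COC(=O)c2ccccc2)[C@@H]2O[C@H]12
F3 | step 4 | racemic epoxy enone (racemate of 10) | O=C1C=C[C@@](O[Si](C)(C)C(C)(C)C)(COC(=O)c2ccccc2)[C@H]2O[C@@H]12.O=C1C=C[C@](O[Si](C)(C)C(C)(C)C)(COC(=O)c2ccccc2)[C@@H]2O[C@H]12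
F4 | step 5 | epoxy allylic alcohol, single enantiomer (C4–OH on the lower face) | O[C@H]1C=C[C@@](O[Si](C)(C)C(C)(C)C)(COC(=O)c2ccccc2)[C@H]2O[C@@H]12
F5 | step 5 | TMEDA-chelated osmate ester of the lower-face C2/C3 diol with free C4–OH | C[N+]1(C)CC[N+](C)(C)[Os-2]12(=O)(=O)O[C@@H]3[C@H](O2)[C@H](O)[C@@H]4O[C@@H]4[C@]3(O[Si](C)(C)C(C)(C)C)COC(=O)c1ccccc1
F6 | step 5 | keto osmate ester (TMEDA-chelated osmate ester of 11) | C[N+]1(C)CC[N+](C)(C)[Os-2]12(=O)(=O)O[C@@H]3[C@H](O2)C(=O)[C@@H]4O[C@@H]4[C@]3(O[Si](C)(C)C(C)(C)C)COC(=O)c1ccccc1
F7 | step 7 | epoxy alcohol from 12 (C4–OH on the lower face) | CC1(C)O[C@@H]2[C@H](O1)[C@H](O)[C@@H]3O[C@@H]3[C@]2(O[Si](C)(C)C(C)(C)C)COC(=O)c1ccccc1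
F8 | step 7 | epoxy mesylate | CC1(C)O[C@@H]2[C@H](O1)[C@H](OS(C)(=O)=O)[C@@H]3O[C@@H]3[C@]2(O[Si](C)(C)C(C)(C)C)COC(=O)c1ccccc1
F9 | step 7 | epoxy iodide (C4–I on the upper face; not isolated) | CC1(C)O[C@@H]2[C@H](O1)[C@@H](I)[C@@H]3O[C@@H]3[C@]2(O[Si](C)(C)C(C)(C)C)COC(=O)c1ccccc1
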